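**Plan**

1. Numbering: ring C1 (carries the chain), C2 (OH), C3 (O-isobutyryl), C4 (Me, OH), C5 (OAc), C6 (O-isobutyryl); chain C7(=CH2)–C8(O-isobutyryl)–C9H2–C10(OH)–C11(Me2)OH; "up" is the ring face that holds C7 and O4.
2. Feature used: on the cyclohexane C1–C6, C7 (on C1) and the tertiary oxygen on C4 are 1,4-cis, with the cis C2/C3 diol between them. This is the imprint of a 2-pyrone whose O–C(=O) unit bridges C4 and C1, and of a cis-enediol ether that has added across its diene.
3. Cuts: C1–C2 and C3–C4 (pyrone + dioxole cycloaddition), C8–C9 (aldol), C7=CH2 and C7–C8 (methylenation and one-carbon extension at the former lactone carbon). The carboxyl on C1 that activates the pyrone is removed by radical decarboxylation.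
4. Forward order: pyrone 4 and dioxole 7; the only carbocycle closes in step 4 as a lactone-bridged bicyclo[2.2.2]octene; C5/C6 diol, decarboxylation, bridge opened to a C1 alkyne; ring esters placed one diol at a time; alkyne to enal, aldol, Evans–Tishchenko, desilylation.
5. Stereochemistry: C1–C4 from the ligand-controlled endo cycloaddition; C5 and C6 from dihydroxylation on the lactone face of the bicycle; ester positions from axial-selective opening of cyclic orthoesters; C8 from an Ipc2B-enolate aldol; C10 from 1,3-anti hydride delivery.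

Key step: step 4

Remark: the diol lactones 9, 10 and 12 are written as [2.2.2] lactones; if the lactone acyl group shifted from O4 to the cis O5, the isomeric lactone would be carried on, because steps 8 and 9 lead to the same triol 14.

**Route**

Step 1
Reactants: 1 dibenzyl malonate; 2 (E)-4-methoxybut-3-en-2-one
Product: 4 benzyl 6-methyl-2-oxo-2H-pyran-3-carboxylate, via dibenzyl 2-[(E)-3-oxobut-1-enyl]malonate 3 (not isolated)
Conditions: NaH (1.0 equiv), THF, 0 °C to rt; then AcOH, toluene, 90 °C
Reagents that add atoms: none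
Why: Addition–elimination of the malonate anion on the β-methoxy enone (vinylogous acyl substitution), then lactonisation of the dienol onto one ester, is the usual entry to 3-carboalkoxy-2-pyrones.

Step 2
Reactants: 5 2,2-dimethyl-1,3-dioxolane
Product: 6 4-chloro-2,2-dimethyl-1,3-dioxolane (racemic)
Conditions: t-BuOCl, hν, 0 °C
Reagents that add atoms: tert-butyl hypochlorite, CC(C)(C)OCl
Why: Radical chain chlorination takes the C–H next to oxygen at C4 (α-oxy radical), the normal site selectivity of ether halogenation, under neutral conditions that spare the ketal.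

Step 3
Reactants: 6 4-chloro-2,2-dimethyl-1,3-dioxolane
Product: 7 2,2-dimethyl-1,3-dioxole
Conditions: t-BuOK, tetraglyme, 0 to 60 °C, product distilled out
Reagents that add atoms: none
Why: E2 dehydrochlorination of the α-chloro ether by a hindered alkoxide should give the volatile cis-enediol ketal, the same chlorination–elimination logic that converts ethylene carbonate into vinylene carbonate.

Step 4
Reactants: 4 benzyl 6-methyl-2-oxo-2H-pyran-3-carboxylate; 7 2,2-dimethyl-1,3-dioxole
Product: 8 endo bicyclic lactone (2-oxabicyclo[2.2.2]oct-5-en-3-one: CO2Bn on C1, Me on C4, C5=C6, C2/C3 acetonide anti to the lactone bridge)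
Conditions: Cu(OTf)2 (10 mol%), (R,R)-t-Bu-BOX (11 mol%), 4 Å MS, CH2Cl2, −20 °C to rt
Reagents that add atoms: none
Why: The pyrone binds divalent copper through its ester and lactone carbonyls, which lowers the diene LUMO, and the electron-rich dioxole adds across the diene termini in a concerted but asynchronous inverse-electron-demand Diels–Alder reaction, the bond to the methyl-bearing terminus (C3–C4) running ahead of C1–C2. The closest known reaction type is the Cu(OTf)2/bis(oxazoline)-catalysed cycloaddition of 3-carboalkoxy-2-pyrones with enol ethers. The carbocycle C1–C6 closes by a suprafacial [4+2] ring closure as the boat of the bicyclo[2.2.2]octene, with O–C7(=O) as the third bridge. C1 and C4 are set together because the bridge spans one face only; C2 and C3 are cis because the dioxole alkene adds suprafacially; their oxygens come out anti to the lactone bridge through the endo transition state (overlap of the dioxole oxygens with the diene, away from the ligand); the absolute sense comes from the tert-butyl group that covers one face of the square-planar chelate, for which the model calls for the (R,R)-ligand. The step needs endo and π-face selectivity only, since the dienophile is symmetric; both rest on two-point chelation of the 3-carboxylate to the chiral copper centre, and the temperature stays at or below rt so that the adduct does not lose CO2.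

Step 5
Reactants: 8 endo bicyclic lactone
Product: 9 diol lactone (C5,C6-diol on the lactone face, benzyl ester on C1)
Conditions: K2OsO2(OH)4 (2 mol%), NMO, citric acid, t-BuOH/H2O, rt
Reagents that add atoms: N-methylmorpholine N-oxide, C[N+]1([O-])CCOCC1; water, O
Why: Upjohn dihydroxylation: OsO4 adds suprafacially to C5=C6 from the face next to the lactone bridge because the other face lies under the CMe2 of the endo acetonide, which sets O5 and O6 up; the acidic buffer should keep O5 from taking over the lactone acyl group.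

Step 6
Reactants: 9 diol lactone
Product: 10 diol lactone acid (CO2H on C1)
Conditions: H2 (1 atm), 10% Pd/C, EtOAc, rt
Reagents that add atoms: none
Why: Hydrogenolysis of the benzyl ester; the alkene is already consumed, and the bridgehead acid cannot decarboxylate thermally because its enol would be an anti-Bredt olefin.

Step 7
Reactants: 10 diol lactone acid
Product: 12 decarboxylated diol lactone (H on C1), via Barton ester 11 (not isolated)
Conditions: 2,2'-dithiobis(pyridine N-oxide), n-Bu3P, THF, 0 °C, dark; then t-BuSH, hν (tungsten lamp), 0 °C to rt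
Reagents that add atoms: none
Why: Barton decarboxylation: the thiohydroxamate ester is made by neutral redox condensation that tolerates the diol, and the σ-type bridgehead C1 radical takes hydrogen from the thiol with necessary retention, so C1 keeps the configuration from step 4.

Step 8
Reactants: 12 decarboxylated diol lactone
Product: 13 bridged lactol (C7 hemiacetal, anomers)
Conditions: i-Bu2AlH (4 equiv), CH2Cl2, −78 °C; aq. potassium sodium tartrate
Reagents that add atoms: none
Why: Partial reduction of the strained bridged lactone to the lactol, the tetrahedral aluminate being stable at −78 °C; two equivalents are consumed by the diol.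

Step 9
Reactants: 13 bridged lactol
Product: 14 alkyne triol (ethynyl on C1; OH on C4, C5, C6; C2/C3 acetonide)
Conditions: dimethyl (1-diazo-2-oxopropyl)phosphonate, K2CO3, MeOH, 0 °C to rt
Reagents that add atoms: dimethyl (1-diazo-2-oxopropyl)phosphonate, COP(=O)(OC)C(=[N+]=[N-])C(C)=O
Why: Ohira–Bestmann (Seyferth–Gilbert) homologation of the lactol through its hydroxy-aldehyde tautomer; only the C1 epimer drawn can rest as a lactol, which works against epimerisation next to the aldehyde.

Step 10
Reactants: 14 alkyne triol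
Product: 16 C6 isobutyrate (OH on C5 and C4), via C5/C6 cyclic orthoisobutyrate 15 (not isolated)
Conditions: i-PrC(OMe)3, PPTS (cat.), CH2Cl2, rt; then 80% aq. AcOH, rt
Reagents that add atoms: trimethyl orthoisobutyrate, CC(C)C(OC)(OC)OC; water, O
Why: Orthoester exchange should engage the secondary cis-5,6-diol under kinetic control (the tertiary C4 hydroxyl is much slower), and acid hydrolysis of the 2-alkoxy-1,3-dioxolane follows the stereoelectronic rule for cyclohexane cis-diols, ester on the axial oxygen (O6) and equatorial hydroxyl (O5) free, in the chair that keeps the C4 methyl and the C1 substituent equatorial.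

Step 11
Reactants: 16 C6 isobutyrate
Product: 17 C5 acetate C6 isobutyrate
Conditions: Ac2O, pyridine, DMAP (cat.), CH2Cl2, 0 °C
Reagents that add atoms: acetic anhydride, CC(=O)OC(C)=O
Why: Acylation of the equatorial secondary C5 hydroxyl; the tertiary C4 hydroxyl does not react at 0 °C.

Step 12
Reactants: 17 C5 acetate C6 isobutyrate
Product: 18 C2,C3,C4-triol
Conditions: TFA/H2O (9:1), CH2Cl2, 0 °C
Reagents that add atoms: none
Why: Acid hydrolysis of the isopropylidene acetal; the esters and the alkyne are stable to cold aqueous acid for the short time needed, and acyl shift to the tertiary O4 is uphill.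

Step 13
Reactants: 18 C2,C3,C4-triol
Product: 20 C3 isobutyrate (OH on C2 and C4), via C2/C3 cyclic orthoisobutyrate 19 (not isolated)
Conditions: i-PrC(OMe)3, PPTS (cat.), CH2Cl2, rt; then 80% aq. AcOH, rt
Reagents that add atoms: trimethyl orthoisobutyrate, CC(C)C(OC)(OC)OC; water, O
Why: The same orthoester exchange and hydrolysis on the cis-2,3-diol (O4 is trans-diaxial to O3 and cannot join a ring): the acyl group is delivered intramolecularly to the hindered axial O3 and the equatorial O2 is released.

Step 14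
Reactants: 20 C3 isobutyrate
Product: 21 C2,C4-bis(triethylsilyl) ether
Conditions: TESOTf (3 equiv), 2,6-lutidine, CH2Cl2, −40 to 0 °C
Reagents that add atoms: triethylsilyl trifluoromethanesulfonate, CC[Si](CC)(CC)OS(=O)(=O)C(F)(F)F
Why: Silylation with a silyl triflate and a hindered pyridine base caps the secondary C2 and tertiary C4 hydroxyls quickly, without the base-induced acyl migration a free O2 next to the C3 ester would invite.

Step 15
Reactants: 21 C2,C4-bis(triethylsilyl) ether
Product: 23 C8 aldehyde (CH2CHO on C1), via alkenyldicyclohexylborane 22 (not isolated)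
Conditions: Cy2BH (from BH3·SMe2 and cyclohexene), THF, 0 °C; then 30% H2O2, pH 7 buffer (NaH2PO4/Na2HPO4), 0 °C to rt
Reagents that add atoms: hydrogen peroxide, OO
Why: Anti-Markovnikov hydroboration of the terminal alkyne with a bulky dialkylborane stops at the alkenylborane, and buffered peroxide oxidation gives the enol and hence the aldehyde, leaving esters and silyl ethers alone.

Step 16
Reactants: 23 C8 aldehyde
Product: 25 enal (C(=CH2)CHO on C1), via Mannich base 24 (not isolated)
Conditions: Eschenmoser's salt, Et3N, CH2Cl2, rt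
Reagents that add atoms: N,N-dimethylmethyleneiminium iodide, C=[N+](C)C.[I-]
Why: α-Methylenation of the aldehyde by Mannich reaction and β-elimination of dimethylamine.

Step 17
Reactants: 26 3-hydroxy-3-methylbutan-2-one
Product: 27 3-methyl-3-(triethylsilyloxy)butan-2-one
Conditions: TESOTf, 2,6-lutidine, CH2Cl2, 0 °C
Reagents that add atoms: triethylsilyl trifluoromethanesulfonate, CC[Si](CC)(CC)OS(=O)(=O)C(F)(F)F
Why: Silylation of the tertiary alcohol with the silyl triflate.

Step 18
Reactants: 27 3-methyl-3-(triethylsilyloxy)butan-2-one; 25 enal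
Product: 30 aldol adduct ((8S)-hydroxy C10 ketone), via enol borinate 28 (not isolated), via boron aldolate 29 (not isolated)
Conditions: Ipc2BCl (enantiomer leading to the 8S adduct), Et3N, Et2O, 0 °C; then 25, −78 to −20 °C; then H2O2, MeOH, pH 7 buffer, 0 °C
Reagents that add atoms: none
Why: Boron aldol reaction of a methyl ketone under reagent control: the enol diisopinocampheylborinate adds through a cyclic Zimmerman–Traxler-type transition state, and the Ipc ligands of the chosen enantiomer are expected to direct it to the Si face of the aldehyde, which sets C8 as S.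

Step 19
Reactants: 30 aldol adduct
Product: 32 tris(triethylsilyl) ether of the target (C8 isobutyrate, C10 OH), via isobutyraldehyde hemiacetal 31 (not isolated)
Conditions: SmI2 (30 mol%), i-PrCHO (6 equiv), THF, −10 °C
Reagents that add atoms: isobutyraldehyde, CC(C)C=O
Why: Evans–Tishchenko reduction: the O8 hemiacetal of isobutyraldehyde delivers its hydride to the C10 ketone within a samarium chelate through a chair-like bicyclic transition state, which sets C10 1,3-anti to C8 and leaves the isobutyrate on O8.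

Step 20
Reactants: 32 tris(triethylsilyl) ether of the target
Product: 33 CNP0348997.1
Conditions: HF·pyridine, pyridine, THF, 0 °C to rt
Reagents that add atoms: none
Why: Fluoride-mediated cleavage of the three triethylsilyl ethers under buffered acidic conditions avoids the base-induced acyl migrations open to the 1,2- and 1,3-hydroxy esters.

**Compound list**

1 | dibenzyl malonate | O=C(CC(=O)OCc1ccccc1)OCc1ccccc1 | starting material
2 | (E)-4-methoxybut-3-en-2-one | CO/C=C/C(C)=O | starting material
3 | dibenzyl 2-[(E)-3-oxobut-1-enyl]malonate (sodium dienolate in the flask) | CC(=O)/C=C/C(C(=O)OCc1ccccc1)C(=O)OCc1ccccc1 | intermediate (not isolated)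
4 | benzyl 6-methyl-2-oxo-2H-pyran-3-carboxylate | CC1=CC=C(C(=O)OCc2ccccc2)C(=O)O1 | intermediate
5 | 2,2-dimethyl-1,3-dioxolane | CC1(C)OCCO1 | starting material
6 | 4-chloro-2,2-dimethyl-1,3-dioxolane (racemic) | CC1(C)OCC(Cl)O1 | intermediate
7 | 2,2-dimethyl-1,3-dioxole | CC1(C)OC=CO1 | intermediate
8 | endo bicyclic lactone: C7(=O)–O4 bridge up, CO2Bn on C1, Me on C4, C5=C6, C2/C3 acetonide down | O=C1O[C@@]2(C)C=C[C@]1(C(=O)OCc4ccccc4)[C@@H]3OC(C)(C)O[C@H]23 | intermediate
9 | diol lactone: as 8 with OH up on C5 and C6 | O=C1O[C@@]2(C)[C@@H](O)[C@@H](O)[C@]1(C(=O)OCc4ccccc4)[C@@H]3OC(C)(C)O[C@H]23 | intermediate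
10 | diol lactone acid: as 9 with CO2H on C1 | O=C1O[C@@]2(C)[C@@H](O)[C@@H](O)[C@]1(C(=O)O)[C@@H]3OC(C)(C)O[C@H]23 | intermediate
11 | Barton ester: O-acyl N-hydroxypyridine-2-thione of 10 | O=C1O[C@@]2(C)[C@@H](O)[C@@H](O)[C@]1(C(=O)ON4C=CC=CC4=S)[C@@H]3OC(C)(C)O[C@H]23 | intermediate (not isolated)
12 | decarboxylated diol lactone: H on C1 | O=C1O[C@@]2(C)[C@@H](O)[C@@H](O)[C@@H]1[C@@H]3OC(C)(C)O[C@H]23 | intermediate
13 | bridged lactol: C7 hemiacetal to O4, mixture of anomers | OC1O[C@@]2(C)[C@@H](O)[C@@H](O)[C@@H]1[C@@H]3OC(C)(C)O[C@H]23 | intermediate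
14 | alkyne triol: ethynyl up on C1; OH up on C4, C5, C6; C2/C3 acetonide down | C#C[C@H]1[C@@H]3OC(C)(C)O[C@@H]3[C@@](C)(O)[C@@H](O)[C@H]1O | intermediate
15 | C5/C6 cyclic methyl orthoisobutyrate of 14 (epimers at the orthoester carbon) | C#C[C@H]1[C@@H]3OC(C)(C)O[C@@H]3[C@@](C)(O)[C@H]4OC(OC)(C(C)C)O[C@@H]14 | intermediate (not isolated)
16 | C6 isobutyrate, OH on C5 and C4 | C#C[C@H]1[C@@H]3OC(C)(C)O[C@@H]3[C@@](C)(O)[C@@H](O)[C@H]1OC(=O)C(C)C | intermediate
17 | C5 acetate, C6 isobutyrate, OH on C4, C2/C3 acetonide | C#C[C@H]1[C@@H]3OC(C)(C)O[C@@H]3[C@@](C)(O)[C@@H](OC(C)=O)[C@H]1OC(=O)C(C)C | intermediate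
18 | C2,C3,C4-triol, C5 acetate, C6 isobutyrate | C#C[C@H]1[C@H](O)[C@H](O)[C@@](C)(O)[C@@H](OC(C)=O)[C@H]1OC(=O)C(C)C | intermediate
19 | C2/C3 cyclic methyl orthoisobutyrate of 18 (epimers at the orthoester carbon) | C#C[C@H]1[C@@H]3OC(OC)(C(C)C)O[C@@H]3[C@@](C)(O)[C@@H](OC(C)=O)[C@H]1OC(=O)C(C)C | intermediate (not isolated)
20 | C3 and C6 isobutyrates, C5 acetate, OH on C2 and C4 | C#C[C@H]1[C@H](O)[C@H](OC(=O)C(C)C)[C@@](C)(O)[C@@H](OC(C)=O)[C@H]1OC(=O)C(C)C | intermediate
21 | C2,C4-bis(triethylsilyl) ether of 20 | C#C[C@H]1[C@H](O[Si](CC)(CC)CC)[C@H](OC(=O)C(C)C)[C@@](C)(O[Si](CC)(CC)CC)[C@@H](OC(C)=O)[C@H]1OC(=O)C(C)C | intermediate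
22 | (E)-alkenyldicyclohexylborane from 21 | C2CCCCC2B(C3CCCCC3)/C=C/[C@H]1[C@H](O[Si](CC)(CC)CC)[C@H](OC(=O)C(C)C)[C@@](C)(O[Si](CC)(CC)CC)[C@@H](OC(C)=O)[C@H]1OC(=O)C(C)C | intermediate (not isolated)
23 | C8 aldehyde: CH2CHO on C1 | O=CC[C@H]1[C@H](O[Si](CC)(CC)CC)[C@H](OC(=O)C(C)C)[C@@](C)(O[Si](CC)(CC)CC)[C@@H](OC(C)=O)[C@H]1OC(=O)C(C)C | intermediate
24 | Mannich base: 2-(dimethylaminomethyl) aldehyde, C7 epimers | O=CC(CN(C)C)[C@H]1[C@H](O[Si](CC)(CC)CC)[C@H](OC(=O)C(C)C)[C@@](C)(O[Si](CC)(CC)CC)[C@@H](OC(C)=O)[C@H]1OC(=O)C(C)C | intermediate (not isolated)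
25 | enal: C(=CH2)CHO on C1 | C=C(C=O)[C@H]1[C@H](O[Si](CC)(CC)CC)[C@H](OC(=O)C(C)C)[C@@](C)(O[Si](CC)(CC)CC)[C@@H](OC(C)=O)[C@H]1OC(=O)C(C)C | intermediate
26 | 3-hydroxy-3-methylbutan-2-one | CC(=O)C(C)(C)O | starting material
27 | 3-methyl-3-(triethylsilyloxy)butan-2-one | CC(=O)C(C)(C)O[Si](CC)(CC)CC | intermediate
28 | enol diisopinocampheylborinate of 27 (Ipc stereochemistry not shown here or in 29) | C=C(OB(C1CC2CC(C1C)C2(C)C)C1CC2CC(C1C)C2(C)C)C(C)(C)O[Si](CC)(CC)CC | intermediate (not isolated)
29 | boron aldolate: O8–B(Ipc)2 | C=C([C@H]1[C@H](O[Si](CC)(CC)CC)[C@H](OC(=O)C(C)C)[C@@](C)(O[Si](CC)(CC)CC)[C@@H](OC(C)=O)[C@H]1OC(=O)C(C)C)[C@H](CC(=O)C(C)(C)O[Si](CC)(CC)CC)OB(C1CC2CC(C1C)C2(C)C)C1CC2CC(C1C)C2(C)C | intermediate (not isolated)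
30 | aldol adduct: (8S)-OH, C10 ketone, C11 OTES | C=C([C@H]1[C@H](O[Si](CC)(CC)CC)[C@H](OC(=O)C(C)C)[C@@](C)(O[Si](CC)(CC)CC)[C@@H](OC(C)=O)[C@H]1OC(=O)C(C)C)[C@H](CC(=O)C(C)(C)O[Si](CC)(CC)CC)O | intermediate
31 | O8 hemiacetal of isobutyraldehyde (samarium alkoxide in the flask, epimers at the hemiacetal carbon) | C=C([C@H]1[C@H](O[Si](CC)(CC)CC)[C@H](OC(=O)C(C)C)[C@@](C)(O[Si](CC)(CC)CC)[C@@H](OC(C)=O)[C@H]1OC(=O)C(C)C)[C@H](CC(=O)C(C)(C)O[Si](CC)(CC)CC)OC(O)C(C)C | intermediate (not isolated)
32 | target with OTES on C2, C4 and C11: (8S) isobutyrate, (10S) OH | C=C([C@H]1[C@H](O[Si](CC)(CC)CC)[C@H](OC(=O)C(C)C)[C@@](C)(O[Si](CC)(CC)CC)[C@@H](OC(C)=O)[C@H]1OC(=O)C(C)C)[C@H](C[C@H](O)C(C)(C)O[Si](CC)(CC)CC)OC(=O)C(C)C | intermediate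
33 | CNP0348997.1 | C=C([C@H]1[C@H](O)[C@H](OC(=O)C(C)C)[C@@](C)(O)[C@@H](OC(C)=O)[C@H]1OC(=O)C(C)C)[C@H](C[C@H](O)C(C)(C)O)OC(=O)C(C)C | target

**Count and risks**

Total steps: 20. Longest linear sequence: 18 steps (2, 3, 4–16, 18–20, from 2,2-dimethyl-1,3-dioxolane).

Step 10. The tertiary C4 hydroxyl may take part in orthoester exchange, or the opening may not follow the axial rule, so that the acyl group lands on the wrong oxygen. Fallback: the order of acylation is reversed. From 14, Bu2SnO (MeOH, reflux) should give the 5,6-O-dibutylstannylene acetal F1. Its equatorial O5, the oxygen that stannylene acetals of cis-diols acylate, is acetylated with AcCl (CH2Cl2, 0 °C) to the 5-O-acetate F2. Isobutyryl chloride, pyridine and DMAP then esterify the axial C6 hydroxyl, and the route is rejoined at 17.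

Step 18. Facial control by the Ipc ligands on a methyl ketone enolate may be weak, or opposed by the bulky ring next to the enal, giving a poor C8 ratio. Fallback: a catalyst-controlled Mukaiyama aldol. From 27, TMSOTf/Et3N gives the silyl enol ether F3. Its addition to 25 (SiCl4, chiral 1,1'-binaphthyl-2,2'-diamine-derived bisphosphoramide 5 mol%, i-Pr2NEt cat., CH2Cl2, −78 °C; catalyst antipode chosen for Si-face addition) passes through the trichlorosilyl aldolate F4. Aqueous NaHCO3/KF work-up then returns the route at 30.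

Step 4. Bond formation at the methyl-bearing pyrone terminus may be slow on the chelated diene, or π-face discrimination poor (the antipodal ligand is the first check of the sense). Fallback: asymmetric catalysis is replaced by resolution. From 4 and 7, Yb(OTf)3 (10 mol%, CH2Cl2, rt) should give the racemic endo adduct rac-8 F5. Steps 5 and 6 applied unchanged give the racemic diol rac-9 F6 and the racemic acid rac-10 F7. The acid is resolved by crystallisation of the 1-phenylethylammonium salt F8 (from whichever amine enantiomer makes the salt of 10 the less soluble one), and acidification with aq. KHSO4 returns the route at 10.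

Further compounds
F1 | step 10 | 5,6-O-dibutylstannylene acetal of 14 | C#C[C@H]1[C@@H]3OC(C)(C)O[C@@H]3[C@@](C)(O)[C@H]4O[Sn](CCCC)(CCCC)O[C@@H]14
F2 | step 10 | 5-O-acetate of 14 (OH on C4 and C6) | C#C[C@H]1[C@@H]3OC(C)(C)O[C@@H]3[C@@](C)(O)[C@@H](OC(C)=O)[C@H]1O
F3 | step 18 | 3-methyl-3-(triethylsilyloxy)-2-(trimethylsilyloxy)but-1-ene | C=C(O[Si](C)(C)C)C(C)(C)O[Si](CC)(CC)CC
F4 | step 18 | trichlorosilyl aldolate (O8–SiCl3) | C=C([C@H]1[C@H](O[Si](CC)(CC)CC)[C@H](OC(=O)C(C)C)[C@@](C)(O[Si](CC)(CC)CC)[C@@H](OC(C)=O)[C@H]1OC(=O)C(C)C)[C@H](CC(=O)C(C)(C)O[Si](CC)(CC)CC)O[Si](Cl)(Cl)Cl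
F5 | step 4 | rac-8 (both enantiomers of the endo adduct) | O=C1O[C@@]2(C)C=C[C@]1(C(=O)OCc4ccccc4)[C@@H]3OC(C)(C)O[C@H]23.O=C1O[C@]2(C)C=C[C@@]1(C(=O)OCc4ccccc4)[C@H]3OC(C)(C)O[C@@H]23
F6 | step 4 | rac-9 (both enantiomers of the diol lactone) | O=C1O[C@@]2(C)[C@@H](O)[C@@H](O)[C@]1(C(=O)OCc4ccccc4)[C@@H]3OC(C)(C)O[C@H]23.O=C1O[C@]2(C)[C@H](O)[C@H](O)[C@@]1(C(=O)OCc4ccccc4)[C@H]3OC(C)(C)O[C@@H]23
F7 | step 4 | rac-10 (both enantiomers of the diol lactone acid) | O=C1O[C@@]2(C)[C@@H](O)[C@@H](O)[C@]1(C(=O)O)[C@@H]3OC(C)(C)O[C@H]23.O=C1O[C@]2(C)[C@H](O)[C@H](O)[C@@]1(C(=O)O)[C@H]3OC(C)(C)O[C@@H]23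
F8 | step 4 | 1-phenylethylammonium salt of 10 (amine stereochemistry not shown) | O=C1O[C@@]2(C)[C@@H](O)[C@@H](O)[C@]1(C(=O)[O-])[C@@H]3OC(C)(C)O[C@H]23.CC([NH3+])c1ccccc1
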